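**Plan**
1. Chain cuts: C16–C17 (dienyl–butenolide, Stille), C13=C14 (aldol addition then elimination), C9–C11 (Negishi coupling at the C9 enol triflate of the bicyclic enone).
2. Core cuts: C3–C4 of ring A (radical ring closure), then C10–C1 and C10–CH3 (two enolate alkylations). This leads back to (R)-carvone, which is ring B with the C8 methyl, the C9 carbonyl and, as its isopropenyl group, C4 with both geminal methyls.
3. Enabling feature: C4 is a quaternary carbon with two methyls, bonded to the ring-fusion CH C5, so it is the tertiary radical of a C5 isopropenyl group after H-atom addition. C3 is a bare ring CH2 reached from C10 through C1–C2, so it can be the terminal carbon of an acrylate hung on C10; the C2 ester steers the closure and is deleted afterwards.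
4. Forward: ring B (carvone) → quaternary C10 by methylation and acrylate-allylation → ring A by C3–C4 closure → de-esterification → C8=C9 enol triflate → chain joined at C9–C11, then C13=C14, then C16–C17.
5. Stereochemistry: C5 comes from (R)-carvone; C10 from alkylation anti to the isopropenyl group, which fixes the trans ring fusion; C13=C14 (E) from E1cB elimination to the conjugated ester; C15=C16 (E) from the (E)-vinylstannane, retained in the Stille coupling.

Key step: step 3

Remark: terpenoid numbering is used (ring A = C1–C5 and C10; ring B = C5–C10; chain C11–C16 outward from C9; C13 carries the CH2OH). Compounds 3, 7, 8, 18 and 19 are carried as epimer mixtures at centres that are destroyed later, so their SMILES leave those centres open.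

**Step 1**
Reactants: 1 (R)-(−)-carvone
Product: 3 6-methylcarvone (C-6 epimers), via lithium enolate of carvone 2 (not isolated)
Conditions: LiN(i-Pr)2, THF, −78 °C; then MeI, −78 → 0 °C
Reagents that add atoms: iodomethane, CI
Why: Kinetic α'-deprotonation gives the cross-conjugated lithium enolate, which is C-methylated (enolate alkylation); the new C6 centre is re-enolised in step 2, so its configuration does not matter.

**Step 2**
Reactants: 3 6-methylcarvone; 4 methyl 2-(bromomethyl)acrylate
Product: 6 methyl 2-{[(1S,6S)-1,3-dimethyl-2-oxo-6-(prop-1-en-2-yl)cyclohex-3-en-1-yl]methyl}prop-2-enoate (acrylate CH2 trans to isopropenyl), via tetrasubstituted lithium enolate 5 (not isolated)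
Conditions: LiN(i-Pr)2, THF, −78 → −20 °C; then 4, −78 → 0 °C
Reagents that add atoms: none
Why: Enolate alkylation (SN2' addition–elimination on the bromomethyl acrylate) creates quaternary C10; the electrophile should enter anti to the neighbouring C5 isopropenyl group, which puts the acrylate CH2 trans to isopropenyl and the methyl cis, as the trans ring fusion requires.

**Step 3**
Reactants: 6 dialkylated carvone acrylate
Product: 7 methyl (4aS,8aS)-4,4,7,8a-tetramethyl-8-oxo-1,2,3,4,4a,5,8,8a-octahydronaphthalene-2-carboxylate (trans-fused; C-2 epimers)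
Conditions: Fe(acac)3 (30 mol %), PhSiH3, EtOH/ethylene glycol, 60 °C
Reagents that add atoms: none
Why: The iron hydride formed from Fe(acac)3 and PhSiH3 transfers a hydrogen atom to the terminal CH2 of the electron-neutral isopropenyl group to give the tertiary C4 radical, which adds to C3, the unsubstituted β-carbon of the α-substituted acrylate; the α-ester radical at C2 is then reduced by divalent iron to the enolate and protonated by ethanol. The closest known reaction type is the iron-catalysed reductive olefin–olefin coupling (hydrogen-atom-transfer-initiated Giese addition) in its intramolecular form. Ring A closes in the 6-endo-trig mode, because the 5-exo alternative would need attack at the fully substituted, ester-bearing C2 and is disfavoured both sterically and by polarity. The only new stereocentre, C2, is temporary and is removed in step 5, so it needs no control; the trans ring fusion is already fixed by the anti relationship of the C5 and C10 substituents, which are both pseudo-equatorial on ring B and within reach of each other. The step needs chemoselective hydrogen-atom transfer to the isopropenyl group over the two electron-poor alkenes, which the higher reactivity of electron-neutral 1,1-disubstituted alkenes towards metal hydrides should secure; the ring B enone cannot intercept the radical because that would form a four-membered ring.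

**Step 4**
Reactants: 7 bicyclic keto ester
Product: 8 (4aS,8aS)-4,4,7,8a-tetramethyl-8-oxo-1,2,3,4,4a,5,8,8a-octahydronaphthalene-2-carboxylic acid (C-2 epimers)
Conditions: LiOH, THF/MeOH/H2O, 40 °C; then 1 M HCl
Reagents that add atoms: lithium hydroxide, [Li+].[OH-]
Why: Ester saponification; the hindered enone should be inert to hydroxide and epimerisation at C2 is of no consequence.

**Step 5**
Reactants: 8 bicyclic keto acid
Product: 9 (4aS,8aS)-2,5,5,8a-tetramethyl-4a,5,6,7,8,8a-hexahydronaphthalen-1(4H)-one
Conditions: 9-mesityl-10-phenylacridinium tetrafluoroborate (5 mol %), PhSSPh (10 mol %), i-Pr2NEt (20 mol %), CF3CH2OH, 450 nm LEDs, rt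
Reagents that add atoms: none
Why: Organophotoredox hydrodecarboxylation: the excited acridinium oxidises the carboxylate, loss of CO2 gives the secondary C2 radical, and hydrogen-atom transfer from thiophenol (formed from PhSSPh) leaves C2 as CH2, deleting the helper group and its stereocentre.

**Step 6**
Reactants: 9 bicyclic enone
Product: 11 (4aS,8aS)-2,5,5,8a-tetramethyl-3,4,4a,5,6,7,8,8a-octahydronaphthalen-1-yl trifluoromethanesulfonate, via lithium enolate 10 (not isolated)
Conditions: LiBH(s-Bu)3, THF, −78 °C; then PhNTf2, −78 °C → rt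
Reagents that add atoms: N-phenylbis(trifluoromethanesulfonimide), O=S(=O)(N(c1ccccc1)S(=O)(=O)C(F)(F)F)C(F)(F)F
Why: Conjugate (1,4) hydride reduction of the enone by the bulky borohydride gives regiospecifically the C8=C9 enolate (C10 is quaternary), and O-sulfonylation (enolate trapping) fixes the tetrasubstituted C8=C9 alkene; no stereocentre is formed.

**Step 7**
Reactants: 11 enol triflate; 12 (4-ethoxy-4-oxobutyl)zinc bromide
Product: 13 ethyl 4-[(4aS,8aS)-2,5,5,8a-tetramethyl-3,4,4a,5,6,7,8,8a-octahydronaphthalen-1-yl]butanoate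
Conditions: Pd(OAc)2 (5 mol %), SPhos (10 mol %), LiCl, THF/NMP, 60 °C
Reagents that add atoms: none
Why: Negishi sp2–sp3 cross-coupling: oxidative addition of the enol triflate to zerovalent palladium, transmetalation from the ester-tolerant alkylzinc and reductive elimination (favoured over β-hydride elimination by the bulky biarylphosphine) form the C9–C11 bond with the alkene position retained.

**Step 8**
Reactants: 14 propargyl alcohol
Product: 15 (E)-3-(tributylstannyl)prop-2-en-1-ol
Conditions: Bu3SnH, AIBN (cat.), neat, 80 °C; minor isomers removed by chromatography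
Reagents that add atoms: tributyltin hydride, CCCC[SnH](CCCC)CCCC
Why: Radical hydrostannation puts tin on the terminal alkyne carbon, and reversible stannyl-radical addition should equilibrate the alkene to the (E)-isomer.

**Step 9**
Reactants: 15 (E)-3-(tributylstannyl)prop-2-en-1-ol
Product: 16 (E)-3-(tributylstannyl)prop-2-enal
Conditions: MnO2, CH2Cl2, rt
Reagents that add atoms: none
Why: Allylic alcohol oxidation with MnO2 stops at the enal and leaves the vinylstannane and its (E)-geometry untouched.

**Step 10**
Reactants: 13 decalinyl butanoate; 16 (E)-3-(tributylstannyl)prop-2-enal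
Product: 18 ethyl (4E)-3-hydroxy-5-(tributylstannyl)-2-{2-[(4aS,8aS)-2,5,5,8a-tetramethyl-3,4,4a,5,6,7,8,8a-octahydronaphthalen-1-yl]ethyl}pent-4-enoate (diastereomer mixture), via lithium ester enolate 17 (not isolated)
Conditions: LiN(i-Pr)2, THF, −78 °C; then 16, −78 °C; aqueous work-up
Reagents that add atoms: none
Why: Aldol addition of the lithium ester enolate to the aldehyde (1,2-addition) forms the C13–C14 bond; the two new stereocentres need no control because both are removed in step 11.

**Step 11**
Reactants: 18 β-hydroxy ester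
Product: 20 ethyl (2E,4E)-5-(tributylstannyl)-2-{2-[(4aS,8aS)-2,5,5,8a-tetramethyl-3,4,4a,5,6,7,8,8a-octahydronaphthalen-1-yl]ethyl}penta-2,4-dienoate, via allylic acetate 19 (not isolated)
Conditions: Ac2O, Et3N, DMAP (cat.), CH2Cl2, 0 °C → rt; then DBU, rt
Reagents that add atoms: none
Why: Acetylation followed by E1cB elimination through the ester enolate gives the conjugated dienoate; the (E)-geometry at C13=C14 (C15 trans to the ester) is expected because the transition state to the (Z)-isomer suffers allylic strain between the ester and the vinyl group.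

**Step 12**
Reactants: 20 stannyl dienoate
Product: 21 (2E,4E)-5-(tributylstannyl)-2-{2-[(4aS,8aS)-2,5,5,8a-tetramethyl-3,4,4a,5,6,7,8,8a-octahydronaphthalen-1-yl]ethyl}penta-2,4-dien-1-ol
Conditions: i-Bu2AlH, CH2Cl2, −78 → 0 °C; Rochelle salt work-up
Reagents that add atoms: none
Why: 1,2-Reduction of the conjugated ester by the aluminium hydride gives the allylic alcohol before the butenolide is present; the vinylstannane and both alkene geometries are unaffected.

**Step 13**
Reactants: 21 dienylstannane alcohol; 22 4-bromofuran-2(5H)-one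
Product: 23 4-[(1E,3E)-4-(hydroxymethyl)-6-[(4aS,8aS)-2,5,5,8a-tetramethyl-3,4,4a,5,6,7,8,8a-octahydronaphthalen-1-yl]hexa-1,3-dien-1-yl]furan-2(5H)-one (target)
Conditions: Pd2(dba)3 (5 mol %), AsPh3 (20 mol %), NMP, rt, dark
Reagents that add atoms: none
Why: Stille coupling: the vinylogous acyl bromide adds to zerovalent palladium and the dienylstannane transmetalates with retention of the (E)-geometry, forming C16–C17 under neutral conditions that the free alcohol and the base-sensitive butenolide should tolerate.

**Compound list**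
1 | (R)-(−)-carvone, (5R)-2-methyl-5-(prop-1-en-2-yl)cyclohex-2-en-1-one | O=C1C[C@H](C(C)=C)CC=C1C | starting material
2 | lithium enolate of carvone (cross-conjugated, not isolated) | [Li]OC1=C[C@H](C(C)=C)CC=C1C | intermediate
3 | 6-methylcarvone, (5R)-2,6-dimethyl-5-(prop-1-en-2-yl)cyclohex-2-en-1-one (C-6 epimers) | O=C1C(C)[C@H](C(C)=C)CC=C1C | intermediate
4 | methyl 2-(bromomethyl)acrylate | C=C(CBr)C(=O)OC | starting material
5 | tetrasubstituted lithium enolate of 3 (not isolated) | [Li]OC1=C(C)[C@H](C(C)=C)CC=C1C | intermediate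
6 | methyl 2-{[(1S,6S)-1,3-dimethyl-2-oxo-6-(prop-1-en-2-yl)cyclohex-3-en-1-yl]methyl}prop-2-enoate | O=C1[C@@](C)(CC(=C)C(=O)OC)[C@H](C(C)=C)CC=C1C | intermediate
7 | methyl (4aS,8aS)-4,4,7,8a-tetramethyl-8-oxo-1,2,3,4,4a,5,8,8a-octahydronaphthalene-2-carboxylate (C-2 epimers) | O=C1[C@@]2(C)CC(C(=O)OC)CC(C)(C)[C@@H]2CC=C1C | intermediate
8 | (4aS,8aS)-4,4,7,8a-tetramethyl-8-oxo-1,2,3,4,4a,5,8,8a-octahydronaphthalene-2-carboxylic acid (C-2 epimers) | O=C1[C@@]2(C)CC(C(=O)O)CC(C)(C)[C@@H]2CC=C1C | intermediate
9 | (4aS,8aS)-2,5,5,8a-tetramethyl-4a,5,6,7,8,8a-hexahydronaphthalen-1(4H)-one | O=C1[C@@]2(C)CCCC(C)(C)[C@@H]2CC=C1C | intermediate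
10 | lithium C8=C9 enolate of the saturated ketone (not isolated) | CC1=C(O[Li])[C@@]2(C)CCCC(C)(C)[C@@H]2CC1 | intermediate
11 | (4aS,8aS)-2,5,5,8a-tetramethyl-3,4,4a,5,6,7,8,8a-octahydronaphthalen-1-yl trifluoromethanesulfonate | CC1=C(OS(=O)(=O)C(F)(F)F)[C@@]2(C)CCCC(C)(C)[C@@H]2CC1 | intermediate
12 | (4-ethoxy-4-oxobutyl)zinc bromide (THF solution) | CCOC(=O)CCC[Zn]Br | starting material
13 | ethyl 4-[(4aS,8aS)-2,5,5,8a-tetramethyl-3,4,4a,5,6,7,8,8a-octahydronaphthalen-1-yl]butanoate | CC1=C(CCCC(=O)OCC)[C@@]2(C)CCCC(C)(C)[C@@H]2CC1 | intermediate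
14 | propargyl alcohol | C#CCO | starting material
15 | (E)-3-(tributylstannyl)prop-2-en-1-ol | OC/C=C/[Sn](CCCC)(CCCC)CCCC | intermediate
16 | (E)-3-(tributylstannyl)prop-2-enal | O=C/C=C/[Sn](CCCC)(CCCC)CCCC | intermediate
17 | lithium enolate of ester 13 (not isolated) | CC1=C(CCC=C(O[Li])OCC)[C@@]2(C)CCCC(C)(C)[C@@H]2CC1 | intermediate
18 | ethyl (4E)-3-hydroxy-5-(tributylstannyl)-2-{2-[(4aS,8aS)-2,5,5,8a-tetramethyl-3,4,4a,5,6,7,8,8a-octahydronaphthalen-1-yl]ethyl}pent-4-enoate (diastereomer mixture) | CC1=C(CCC(C(O)/C=C/[Sn](CCCC)(CCCC)CCCC)C(=O)OCC)[C@@]2(C)CCCC(C)(C)[C@@H]2CC1 | intermediate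
19 | 3-O-acetate of 18 (not isolated) | CC1=C(CCC(C(OC(C)=O)/C=C/[Sn](CCCC)(CCCC)CCCC)C(=O)OCC)[C@@]2(C)CCCC(C)(C)[C@@H]2CC1 | intermediate
20 | ethyl (2E,4E)-5-(tributylstannyl)-2-{2-[(4aS,8aS)-2,5,5,8a-tetramethyl-3,4,4a,5,6,7,8,8a-octahydronaphthalen-1-yl]ethyl}penta-2,4-dienoate | CC1=C(CC/C(=C\C=C\[Sn](CCCC)(CCCC)CCCC)C(=O)OCC)[C@@]2(C)CCCC(C)(C)[C@@H]2CC1 | intermediate
21 | (2E,4E)-5-(tributylstannyl)-2-{2-[(4aS,8aS)-2,5,5,8a-tetramethyl-3,4,4a,5,6,7,8,8a-octahydronaphthalen-1-yl]ethyl}penta-2,4-dien-1-ol | CC1=C(CC/C(=C\C=C\[Sn](CCCC)(CCCC)CCCC)CO)[C@@]2(C)CCCC(C)(C)[C@@H]2CC1 | intermediate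
22 | 4-bromofuran-2(5H)-one | O=C1OCC(Br)=C1 | starting material
23 | 4-[(1E,3E)-4-(hydroxymethyl)-6-[(4aS,8aS)-2,5,5,8a-tetramethyl-3,4,4a,5,6,7,8,8a-octahydronaphthalen-1-yl]hexa-1,3-dien-1-yl]furan-2(5H)-one | CC1=C(CC/C(=C\C=C\C2=CC(=O)OC2)CO)[C@@]2(C)CCCC(C)(C)[C@@H]2CC1 | target

**Count and risks**
Total steps: 13. Longest linear sequence: 11 (steps 1–7 and 10–13); steps 8 and 9 form the side branch.

Steps most likely to fail:

- **Step 3.** The hydrogen atom may be transferred to the acrylate or the enone instead of the isopropenyl group, giving plain reduction, or the C4 radical may be quenched before it closes the ring. The fallback sets out from 6 and comes back at 7. Ionic Markovnikov addition of HBr to the isopropenyl group (HBr in AcOH, CH2Cl2, 0 °C) gives the tertiary bromide F1. Slow addition of Bu3SnH/AIBN in refluxing benzene then generates the same C4 radical by bromine abstraction; it closes ring A 6-endo onto the acrylate and is reduced by the stannane to 7.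

- **Step 7.** Transmetalation of the primary alkylzinc to the hindered vinylpalladium may be slow, so that β-hydride elimination or reduction of the triflate takes over. The fallback sets out from 11 and comes back at 13, and makes the C9–C11 bond with an sp carbon instead. Sonogashira coupling of 11 with but-3-yn-1-ol (Pd(PPh3)4, CuI, Et3N, DMF) gives the enynol F2. Hydrogenation over RhCl(PPh3)3 saturates only the triple bond and leaves the tetrasubstituted C8=C9 alkene, giving the alcohol F3. Oxidation (TEMPO, PhI(OAc)2, MeCN/H2O) gives the acid F4, and EtI/K2CO3 in DMF returns ester 13.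

- **Step 11.** The elimination may give poor E/Z control, or the allylic acetate next to the vinylstannane may ionise. The fallback sets out from 13 and comes back at 20, bypassing steps 10 and 11. The lithium enolate of 13 is treated with ClP(OEt)2 and the product oxidised with H2O2 to the α-phosphono ester F5. Horner–Wadsworth–Emmons olefination of F5 (NaH, THF, 0 °C) with aldehyde 16 forms C13=C14 directly, with the β-substituent trans to the ester as is usual for stabilised phosphonates, to give 20.

**Further compounds**
F1 | step 3 | methyl 2-{[(1S,6R)-6-(2-bromopropan-2-yl)-1,3-dimethyl-2-oxocyclohex-3-en-1-yl]methyl}prop-2-enoate | O=C1[C@@](C)(CC(=C)C(=O)OC)[C@H](C(C)(C)Br)CC=C1C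
F2 | step 7 | 4-[(4aS,8aS)-2,5,5,8a-tetramethyl-3,4,4a,5,6,7,8,8a-octahydronaphthalen-1-yl]but-3-yn-1-ol | CC1=C(C#CCCO)[C@@]2(C)CCCC(C)(C)[C@@H]2CC1
F3 | step 7 | 4-[(4aS,8aS)-2,5,5,8a-tetramethyl-3,4,4a,5,6,7,8,8a-octahydronaphthalen-1-yl]butan-1-ol | CC1=C(CCCCO)[C@@]2(C)CCCC(C)(C)[C@@H]2CC1
F4 | step 7 | 4-[(4aS,8aS)-2,5,5,8a-tetramethyl-3,4,4a,5,6,7,8,8a-octahydronaphthalen-1-yl]butanoic acid | CC1=C(CCCC(=O)O)[C@@]2(C)CCCC(C)(C)[C@@H]2CC1
F5 | step 11 | ethyl 2-(diethoxyphosphoryl)-4-[(4aS,8aS)-2,5,5,8a-tetramethyl-3,4,4a,5,6,7,8,8a-octahydronaphthalen-1-yl]butanoate (C-2 epimers) | CC1=C(CCC(P(=O)(OCC)OCC)C(=O)OCC)[C@@]2(C)CCCC(C)(C)[C@@H]2CC1
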